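## Structural features

The target is a 3,8''-linked biflavonoid. A 5,7,4'-trihydroxyflavanone (rings A, B and C) is bonded through C3 to C8 of a 5,7,3',4'-tetraoxygenated flavone, whose benzo ring is ring D, and only the flavone 7-oxygen carries a hydrogen sulfate. The two stereocentres are adjacent: C2 (R, bearing ring B) and C3 (S, bearing ring D), with the two aryl groups trans on ring C. C3 is a tertiary sp3 carbon between the C4 carbonyl and an arene substituted at both ortho positions (C7–O and C8a–O of ring D), so C3–C8 is the congested bond. Fragile points are the aryl sulfate (lost in acid), the acidic C3–H (enolisation can expel O1 from C2, opening ring C and scrambling C2), the benzylic C2–O1 bond (ionises in strong acid) and six free phenols. The difficulty is twofold: making the hindered C3–C8 bond with both stereocentres defined, and singling out one phenolic oxygen of seven without exposing the flavanone to strong base or acid. The key step exploits ring A: O1 sits on C8a and the C4 carbonyl on the neighbouring C4a, with the 5-oxygen next to C4a and the 7-oxygen meta to both, which is the pattern left when an oxygen nucleophile and an acyl group add across a 3,5-dioxygenated benzyne.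

## Logic of the disconnections

**29 to 26.** The six benzyl O–C bonds, the O–S bond of the sulfate and the acetal O–C bond on the flavone 7-oxygen are cut. The sulfate is the most fragile group, so it is placed as late as the protecting groups allow. Going back through 28 and 27 to 26 replaces a polar, acid-sensitive polyphenol by one neutral compound in which six oxygens carry one kind of group and the seventh another. The forward steps must be orthogonal without stressing ring C: acid mild enough for C2–O1, a sulfation base too weak to enolise C3, and hydrogenolysis that leaves both pyranones alone.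

**26 to 18 and 23.** O1–C8a and C4–C4a are cut, which removes ring A as 25 and opens ring C to 18 (used as 24). Ring A is symmetric and achiral, whereas the C3–C8 bond and both stereocentres stay in a chain that aldol chemistry can build. The forward step must put oxygen on the aryne carbon remote from the flanking ether, let the aryl anion reach the ester before any proton does, and keep the alkoxide from fragmenting by retro-aldol.

**18 to 14 and 15.** The C2–C3 bond (flavanone numbering) is cut as an aldol bond, and the ester is traced through 17 to an auxiliary-bearing imide. Both stereocentres then come from an achiral aldehyde and an arylacetic acid derivative in one step. The aldol must be anti- and face-selective with an enolate whose arene is substituted at both ortho positions, and exchanging the auxiliary for methoxide must not reverse the aldol.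

**14 to 8.** The N–acyl bond is cut to 11 and 12, the carboxyl carbon of 11 is traced to the terminal alkene of 9 (one carbon lost), and the acetal on O7 is cut to give 8. The acetic acid side chain becomes an allyl group, and the oxygen to be sulfated is marked while it is the only free phenol. The alkene must be cleaved without harming benzyl ethers or the flavone double bond.

**8 to 5.** The C8–CH2 bond is traced through a [3,3] shift to the O7–allyl bond of 7, and the allyl and 5-O-benzyl O–C bonds are cut to give 5. The hindered C–C bond at C8 thus comes from an easy O-alkylation. The forward steps need the acidity difference between the 7- and 5-hydroxyls, and migration to C8 and not C6.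

**5 to 1 and 2.** The flavone C2–C3 and O1–C2 bonds are cut (through 4 and 3). The ortho-hydroxyls of 1 are equivalent, so no protecting group is needed and only one flavone can form. The forward step needs C-acylation of a polyanion in preference to O-acylation.

**23 to 19.** The C–Si and O–S bonds are traced through 22 and 21 to the C–Br bond of 20, which is cut to give 19. The aryne precursor is reduced to a symmetric phenol. The bromination must go ortho to the hydroxyl and not para.

## Other disconnections considered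

**Alternative 1:** The cut falls on C3–C4 and on the bond from C2 to C1' of ring B; O1–C8a is left for a later displacement of fluoride.
- **Forward step:** the (E)-alkenyl boronate A2 (flavone on the future C3, boron on the future C2) would form an ate complex with aryllithium A3. Pd(OAc)2 with a MandyPhos ligand would then join the acyl–palladium species from acid chloride A4 to C3 while ring B shifts from boron to C2, giving β-boryl ketone A1.
- **In its favour:** both stereocentres would come from one catalytic, ligand-controlled step, and their anti relationship follows from the (E)-geometry and anti addition. No fluoride is used, so the flavone 7-oxygen can carry a silyl ether removable under neutral conditions. On this point, and in needing no stoichiometric auxiliary, it is better than the chosen plan.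
- **Against it here:** 1,2-disubstituted alkenyl boronates are reluctant partners in this coupling, and here the alkene carbon bears a doubly ortho-substituted arene while the acyl group is itself 2,6-disubstituted. A1 would still need C–B oxidation and a fluoride displacement on a ring deactivated by two ether donors, run through the alkoxide of a β-hydroxy ketone that can fragment or dehydrate.
- **Comparison:** on structure both plans keep ring A as a late, simple unit. On mechanism the chosen plan closes ring C in the same event that attaches ring A, whereas here the weakest step comes after the key step. On step economy the two are about equal, since A2 should take about as many steps as 11 and two operations follow A1 before the common end game.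

**Alternative 2:** The cut is C3–C4 alone, made with reversed polarity; O1–C8a and O1–C2 are already present in aldehyde A6.
- **Forward step:** Cs2CO3 would expel p-toluenesulfinate from A6 to give an ortho-quinone methide spanning flavone O7, C7, C8 and C3. The acyl anion equivalent formed from the ring A aldehyde and an N-mesityl triazolylidene would add to C3 and close ring C, giving A5.
- **In its favour:** A5 is the same compound as 27, so the flavone 7-hydroxyl arrives free where the sulfate belongs, with no acetal to put on or take off. Here it is better than the chosen plan by two steps at the end. The catalyst is organic, C2 is fixed beforehand in the ether, and C3 should follow by substrate control.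
- **Against it here:** A6 is harder to reach than 18. It needs the aryl ether of a secondary benzylic alcohol next to a sulfonyl-bearing carbon, and under base that carbon can expel the ring A aryloxide (vinyl sulfone formation) in competition with sulfinate loss. The quinone methide carbon is fully substituted and hindered, and the phenoxide product would sit in carbonate base, which can open ring C.
- **Comparison:** both plans rest on an untested ring closure. The chosen one forms two bonds and brings ring A in as a symmetric unit, whereas this one forms one bond and must attach a ring A aldehyde earlier. Overall length should be similar.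

**Alternative 3:** The cut falls on C3–C8 of the flavone and on O1–C2.
- **Forward step:** PhI(OH)OTs would convert the enol of the β,β-diaryl ketone A8 into a C3–iodine species (trivalent iodine). Ring D would shift from C2 to C3 as iodobenzene leaves, and the ring A phenol would open the bridged ion at C2, giving A7.
- **In its favour:** the hindered C3–C8 bond is made by a 1,2-shift from a carbon where the flavone can be installed by conjugate addition, and A8 has a single stereocentre that a catalytic asymmetric conjugate arylation of an enone could set. The shift has a close relative in the oxidative rearrangement of flavanones and chalcones to isoflavone-type products. This is probably the shortest route, and on step economy it is better than the chosen plan.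
- **Against it here:** two aryl groups sit on C2 and either may migrate. The acetate slows ring B, but ring D is attached through a doubly ortho-substituted carbon and carries the electron-poor pyranone. The oxidant also attacks electron-rich phenols such as the ring A phenol, and can dehydrogenate the product further. The C2 stereocentre must pass through a bridged or open benzylic cation; the (S)-ketone A8 would be needed if the phenol enters anti to the migrating ring.
- **Comparison:** on structure it addresses the hardest bond most directly. On mechanism it has more ways to go astray, and its stereocentre is rebuilt during the step, whereas both stereocentres are spectators in the chosen plan.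

Key step: step 11

Remark on the structures: precursor and product were checked atom by atom and centre by centre and agree (anti-(2S,3R) ester to (2R,3S)-trans flavanone with retention at both centres), so no structure is changed.

Remark on the precursor: a free hydroxyl would hand its proton to the aryl anion, and a preformed alkoxide would fragment; 18 therefore enters the key step as its trimethylsilyl ether 24, made in the flask.

Remark on the sulfate: 28 and 29 are drawn as free hydrogen sulfates but are to be handled as sodium salts, the acid form being released only by cold cation exchange.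

## Route

Step 1
Reactants: 1 2,4,6-trihydroxyacetophenone; 2 3,4-bis(benzyloxy)benzoic acid
Product: 5 2-[3,4-bis(benzyloxy)phenyl]-5,7-dihydroxy-4H-chromen-4-one, via acid chloride 3 (not isolated), via diketone 4 (not isolated)
Conditions: 2, (COCl)2, cat. DMF, CH2Cl2, rt, evaporate; 1, LiN(SiMe3)2 (5 equiv), THF, −78 → −10 °C, then 3, −78 °C → rt; HCl quench, then AcOH, cat. H2SO4, 60 °C
Reagents that add atoms: none
Why: Baker–Venkataraman-type direct C-acylation of the lithium polyanion of 1 by 3 gives diketone 4, which closes by acid-catalysed cyclodehydration; the two ortho-hydroxyls of 1 are equivalent, so only one flavone can form.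

Step 2
Reactants: 5
Product: 7 7-(allyloxy)-5-(benzyloxy)-2-[3,4-bis(benzyloxy)phenyl]-4H-chromen-4-one, via 7-O-allyl ether 6 (not isolated)
Conditions: allyl bromide (1.05 equiv), K2CO3, DMF, rt; then BnBr (1.5 equiv), 70 °C
Reagents that add atoms: allyl bromide C=CCBr; benzyl bromide BrCc1ccccc1
Why: Two Williamson etherifications in sequence; the 7-hydroxyl is far more acidic and is not hydrogen-bonded, so it takes the first halide at room temperature, and the chelated 5-hydroxyl is benzylated only on heating.

Step 3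
Reactants: 7
Product: 8 8-allyl-5-(benzyloxy)-2-[3,4-bis(benzyloxy)phenyl]-7-hydroxy-4H-chromen-4-one
Conditions: PhNEt2, 200 °C
Reagents that add atoms: none
Why: Aromatic Claisen rearrangement; in 7-allyloxychromones the allyl group goes to C8, the angular position next to the ring fusion (as in 2-naphthyl allyl ethers), and C6 is also screened by the 5-benzyloxy group.

Step 4
Reactants: 8
Product: 9 8-allyl-5-(benzyloxy)-2-[3,4-bis(benzyloxy)phenyl]-7-(methoxymethoxy)-4H-chromen-4-one
Conditions: MOMCl, i-Pr2NEt, CH2Cl2, 0 °C → rt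
Reagents that add atoms: chloromethyl methyl ether COCCl
Why: O-alkylation of the only free, acidic phenol; the acetal tolerates ozone, base and fluoride and is later removed by mild acid without touching benzyl ethers.

Step 5
Reactants: 9
Product: 11 {5-(benzyloxy)-2-[3,4-bis(benzyloxy)phenyl]-7-(methoxymethoxy)-4-oxo-4H-chromen-8-yl}acetic acid, via aldehyde 10 (not isolated)
Conditions: O3, acetone/H2O (95:5), 0 °C (Sudan Red 7B end point); then NaClO2, NaH2PO4, 2-methyl-2-butene, t-BuOH/H2O, rt
Reagents that add atoms: ozone [O-][O+]=O; sodium chlorite [Na+].[O-]Cl=O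
Why: Ozonolysis in wet acetone gives the aldehyde directly (water intercepts the carbonyl oxide), and Pinnick oxidation follows in the same flask; the terminal alkene reacts far faster than the flavone C2=C3 bond or the alkoxyarenes, and the dye marks the end point.

Step 6
Reactants: 11; 12 (4R)-4-benzyl-1,3-oxazolidin-2-one
Product: 14 (4R)-4-benzyl-3-({5-(benzyloxy)-2-[3,4-bis(benzyloxy)phenyl]-7-(methoxymethoxy)-4-oxo-4H-chromen-8-yl}acetyl)-1,3-oxazolidin-2-one, via mixed anhydride 13 (not isolated)
Conditions: PivCl, Et3N, THF, −20 °C; then 12, LiCl, −20 °C → rt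
Reagents that add atoms: none
Why: N-acylation of the oxazolidinone by a pivalic mixed anhydride under LiCl/Et3N activation; the hindered pivaloyl carbonyl is not attacked.

Step 7
Reactants: 14; 15 4-(benzyloxy)benzaldehyde
Product: 17 (4R)-4-benzyl-3-[(2S,3R)-3-[4-(benzyloxy)phenyl]-2-{5-(benzyloxy)-2-[3,4-bis(benzyloxy)phenyl]-7-(methoxymethoxy)-4-oxo-4H-chromen-8-yl}-3-hydroxypropanoyl]-1,3-oxazolidin-2-one, via silyl ether 16 (not isolated)
Conditions: MgCl2 (0.2 equiv), Et3N, Me3SiCl, EtOAc, rt; then 1 M HCl/THF, 0 °C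
Reagents that add atoms: none
Why: Magnesium-halide-catalysed direct anti-aldol of an N-acyloxazolidinone with a non-enolisable aromatic aldehyde; the chelated (Z)-magnesium enolate should take the aldehyde through a boat-like transition state on the face away from the benzyl group of the (R)-auxiliary, setting C2 (S) and C3 (R) anti. Silylation of the aldolate to 16 turns the catalyst over and blocks retro-aldol equilibration.

Step 8
Reactants: 17
Product: 18 methyl (2S,3R)-3-[4-(benzyloxy)phenyl]-2-{5-(benzyloxy)-2-[3,4-bis(benzyloxy)phenyl]-7-(methoxymethoxy)-4-oxo-4H-chromen-8-yl}-3-hydroxypropanoate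
Conditions: MeMgBr, MeOH, CH2Cl2, 0 °C
Reagents that add atoms: methanol CO
Why: Transesterification by MeOMgBr; the magnesium chelate of the aldolate directs methoxide to the exocyclic acyl group and should hold the adduct against retro-aldol cleavage and epimerisation at 0 °C, and 12 is recovered.

Step 9
Reactants: 19 3,5-bis(benzyloxy)phenol
Product: 20 3,5-bis(benzyloxy)-2-bromophenol
Conditions: NBS (1.0 equiv), i-Pr2NH (10 mol%), CH2Cl2, −78 → 0 °C
Reagents that add atoms: N-bromosuccinimide O=C1CCC(=O)N1Br
Why: Amine-mediated electrophilic bromination, which delivers bromine ortho to a phenolic hydroxyl; the two ortho positions are equivalent and the para position lies between two benzyloxy groups.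

Step 10
Reactants: 20
Product: 23 3,5-bis(benzyloxy)-2-(trimethylsilyl)phenyl trifluoromethanesulfonate, via silyl ether 21 (not isolated), via lithium phenoxide 22 (not isolated)
Conditions: (Me3Si)2NH, THF, 65 °C, evaporate; n-BuLi, THF, −78 °C → rt; Tf2O, −78 °C
Reagents that add atoms: hexamethyldisilazane C[Si](C)(C)N[Si](C)(C)C; triflic anhydride O=S(=O)(OS(=O)(=O)C(F)(F)F)C(F)(F)F
Why: O-silylation, bromine–lithium exchange (faster than benzylic deprotonation at −78 °C), retro-Brook shift of silicon from oxygen to carbon and O-triflation; this is the standard sequence to ortho-silylaryl triflates.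

Step 11
Reactants: 18; 23
Product: 26 (2R,3S)-5,7-bis(benzyloxy)-2-[4-(benzyloxy)phenyl]-3-{5-(benzyloxy)-2-[3,4-bis(benzyloxy)phenyl]-7-(methoxymethoxy)-4-oxo-4H-chromen-8-yl}-2,3-dihydro-4H-chromen-4-one, via silyl ether 24 (not isolated), via aryne 25 (not isolated)
Conditions: 18, Me3SiNMe2, CH2Cl2, rt, evaporate; 23 (2.5 equiv), CsF (6 equiv), 18-crown-6 (1 equiv), THF, 0 °C → rt; pH 7 phosphate buffer, 0 °C
Reagents that add atoms: none
Why: Proposed new method: fluoride removes silicon from 23 to give aryne 25 and, at a comparable rate, from 24 to give a caesium alkoxide in a medium with no proton donor; the alkoxide oxygen adds to the aryne carbon remote from the flanking benzyloxy group (O1–C8a), and the aryl anion left beside that group attacks the methyl ester (C4a–C4) and expels methoxide, which the silyl electrophiles present (Me3SiF, excess 23) can capture. The closest known reaction type is the aryne annulation of salicylate esters to xanthones (oxygen addition, then intramolecular acylation); its extension to an aliphatic β-silyloxy ester is untested. Ring C closes by 6-exo-trig acyl substitution of the aryl anion on the ester carbonyl. No stereocentre is made: the C2–O and C3–H bonds are untouched, so the (R)-carbinol and the adjacent centre of 18 are carried over with retention and appear as the (2R,3S)-trans pair. Regioselectivity rests on the benzyloxy group next to the triple bond, which distorts the aryne and stabilises negative charge on its neighbouring carbon, so that oxygen ends on C8a and the carbonyl on C4a beside the 5-oxygen; the second benzyloxy group is meta to the attacked carbon and should not oppose this. Chemoselectivity rests on the silyl ether: it keeps the alkoxide concentration low against retro-aldol cleavage and leaves no hydroxyl proton to quench the aryl anion, while the excess of 23 should keep methoxide from enolising C3 of the product.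

Step 12
Reactants: 26
Product: 27 (2R,3S)-5,7-bis(benzyloxy)-2-[4-(benzyloxy)phenyl]-3-{5-(benzyloxy)-2-[3,4-bis(benzyloxy)phenyl]-7-hydroxy-4-oxo-4H-chromen-8-yl}-2,3-dihydro-4H-chromen-4-one
Conditions: 2 M HCl, MeOH/THF, 40 °C
Reagents that add atoms: none
Why: Acid-catalysed acetal cleavage of the aryl methoxymethyl ether, with benzyl ethers retained; reversible ionisation of C2–O1 would reclose to the more stable trans isomer because acid does not touch C3, and loss of a peri benzyl group would be harmless because chelated 5-hydroxyls are not sulfated in step 13.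

Step 13
Reactants: 27
Product: 28 8-{(2R,3S)-5,7-bis(benzyloxy)-2-[4-(benzyloxy)phenyl]-4-oxo-3,4-dihydro-2H-chromen-3-yl}-5-(benzyloxy)-2-[3,4-bis(benzyloxy)phenyl]-4-oxo-4H-chromen-7-yl hydrogen sulfate
Conditions: SO3·pyridine (6 equiv), pyridine, rt → 40 °C; aq. NaHCO3
Reagents that add atoms: sulfur trioxide–pyridine complex O=S(=O)=O.c1ccncc1
Why: O-sulfonation of the only free phenol by an amine–SO3 complex; pyridine is too weak a base to enolise C3, and the monoester is kept as its sodium salt so that it cannot catalyse its own hydrolysis.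

Step 14
Reactants: 28
Product: 29 8-[(2R,3S)-5,7-dihydroxy-2-(4-hydroxyphenyl)-4-oxo-3,4-dihydro-2H-chromen-3-yl]-2-(3,4-dihydroxyphenyl)-5-hydroxy-4-oxo-4H-chromen-7-yl hydrogen sulfate
Conditions: H2 (1 atm), 10% Pd/C, THF/MeOH, rt; cold Dowex 50W (H+ form) if the free acid is required
Reagents that add atoms: none
Why: Hydrogenolysis of six aryl benzyl ethers under neutral, low-pressure conditions, which should leave the aryl sulfate salt, the flavone C2=C3 bond, the flavanone carbonyl and the C2–O1 bond intact; no stereocentre is touched.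

## Compound list

1 | 2,4,6-trihydroxyacetophenone | CC(=O)c1c(O)cc(O)cc1O | starting material
2 | 3,4-bis(benzyloxy)benzoic acid | O=C(O)c1ccc(OCc2ccccc2)c(OCc2ccccc2)c1 | starting material
3 | 3,4-bis(benzyloxy)benzoyl chloride | O=C(Cl)c1ccc(OCc2ccccc2)c(OCc2ccccc2)c1 | intermediate
4 | 1-[3,4-bis(benzyloxy)phenyl]-3-(2,4,6-trihydroxyphenyl)propane-1,3-dione | O=C(CC(=O)c1c(O)cc(O)cc1O)c1ccc(OCc2ccccc2)c(OCc2ccccc2)c1 | intermediate
5 | 2-[3,4-bis(benzyloxy)phenyl]-5,7-dihydroxy-4H-chromen-4-one | O=c1cc(-c2ccc(OCc3ccccc3)c(OCc3ccccc3)c2)oc2cc(O)cc(O)c12 | intermediate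
6 | 7-(allyloxy)-2-[3,4-bis(benzyloxy)phenyl]-5-hydroxy-4H-chromen-4-one | C=CCOc1cc(O)c2c(=O)cc(-c3ccc(OCc4ccccc4)c(OCc4ccccc4)c3)oc2c1 | intermediate
7 | 7-(allyloxy)-5-(benzyloxy)-2-[3,4-bis(benzyloxy)phenyl]-4H-chromen-4-one | C=CCOc1cc(OCc2ccccc2)c2c(=O)cc(-c3ccc(OCc4ccccc4)c(OCc4ccccc4)c3)oc2c1 | intermediate
8 | 8-allyl-5-(benzyloxy)-2-[3,4-bis(benzyloxy)phenyl]-7-hydroxy-4H-chromen-4-one | C=CCc1c(O)cc(OCc2ccccc2)c2c(=O)cc(-c3ccc(OCc4ccccc4)c(OCc4ccccc4)c3)oc12 | intermediate
9 | 8-allyl-5-(benzyloxy)-2-[3,4-bis(benzyloxy)phenyl]-7-(methoxymethoxy)-4H-chromen-4-one | C=CCc1c(OCOC)cc(OCc2ccccc2)c2c(=O)cc(-c3ccc(OCc4ccccc4)c(OCc4ccccc4)c3)oc12 | intermediate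
10 | {5-(benzyloxy)-2-[3,4-bis(benzyloxy)phenyl]-7-(methoxymethoxy)-4-oxo-4H-chromen-8-yl}acetaldehyde | O=CCc1c(OCOC)cc(OCc2ccccc2)c2c(=O)cc(-c3ccc(OCc4ccccc4)c(OCc4ccccc4)c3)oc12 | intermediate
11 | {5-(benzyloxy)-2-[3,4-bis(benzyloxy)phenyl]-7-(methoxymethoxy)-4-oxo-4H-chromen-8-yl}acetic acid | O=C(O)Cc1c(OCOC)cc(OCc2ccccc2)c2c(=O)cc(-c3ccc(OCc4ccccc4)c(OCc4ccccc4)c3)oc12 | intermediate
12 | (4R)-4-benzyl-1,3-oxazolidin-2-one | O=C1N[C@H](Cc2ccccc2)CO1 | starting material
13 | mixed anhydride of 11 with pivalic acid | CC(C)(C)C(=O)OC(=O)Cc1c(OCOC)cc(OCc2ccccc2)c2c(=O)cc(-c3ccc(OCc4ccccc4)c(OCc4ccccc4)c3)oc12 | intermediate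
14 | (4R)-4-benzyl-3-({5-(benzyloxy)-2-[3,4-bis(benzyloxy)phenyl]-7-(methoxymethoxy)-4-oxo-4H-chromen-8-yl}acetyl)-1,3-oxazolidin-2-one | O=C(Cc1c(OCOC)cc(OCc2ccccc2)c2c(=O)cc(-c3ccc(OCc4ccccc4)c(OCc4ccccc4)c3)oc12)N1[C@H](Cc2ccccc2)COC1=O | intermediate
15 | 4-(benzyloxy)benzaldehyde | O=Cc1ccc(OCc2ccccc2)cc1 | starting material
16 | trimethylsilyl ether of 17 | O=C([C@@H](c1c(OCOC)cc(OCc2ccccc2)c2c(=O)cc(-c3ccc(OCc4ccccc4)c(OCc4ccccc4)c3)oc12)[C@@H](O[Si](C)(C)C)c1ccc(OCc2ccccc2)cc1)N1[C@H](Cc2ccccc2)COC1=O | intermediate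
17 | (4R)-4-benzyl-3-[(2S,3R)-3-[4-(benzyloxy)phenyl]-2-{5-(benzyloxy)-2-[3,4-bis(benzyloxy)phenyl]-7-(methoxymethoxy)-4-oxo-4H-chromen-8-yl}-3-hydroxypropanoyl]-1,3-oxazolidin-2-one | O=C([C@@H](c1c(OCOC)cc(OCc2ccccc2)c2c(=O)cc(-c3ccc(OCc4ccccc4)c(OCc4ccccc4)c3)oc12)[C@@H](O)c1ccc(OCc2ccccc2)cc1)N1[C@H](Cc2ccccc2)COC1=O | intermediate
18 | methyl (2S,3R)-3-[4-(benzyloxy)phenyl]-2-{5-(benzyloxy)-2-[3,4-bis(benzyloxy)phenyl]-7-(methoxymethoxy)-4-oxo-4H-chromen-8-yl}-3-hydroxypropanoate | COC(=O)[C@@H](c1c(OCOC)cc(OCc2ccccc2)c2c(=O)cc(-c3ccc(OCc4ccccc4)c(OCc4ccccc4)c3)oc12)[C@@H](O)c1ccc(OCc2ccccc2)cc1 | intermediate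
19 | 3,5-bis(benzyloxy)phenol | Oc1cc(OCc2ccccc2)cc(OCc2ccccc2)c1 | starting material
20 | 3,5-bis(benzyloxy)-2-bromophenol | Oc1cc(OCc2ccccc2)cc(OCc2ccccc2)c1Br | intermediate
21 | [3,5-bis(benzyloxy)-2-bromophenoxy]trimethylsilane | C[Si](C)(C)Oc1cc(OCc2ccccc2)cc(OCc2ccccc2)c1Br | intermediate
22 | lithium 3,5-bis(benzyloxy)-2-(trimethylsilyl)phenoxide | [Li+].[O-]c1cc(OCc2ccccc2)cc(OCc2ccccc2)c1[Si](C)(C)C | intermediate
23 | 3,5-bis(benzyloxy)-2-(trimethylsilyl)phenyl trifluoromethanesulfonate | C[Si](C)(C)c1c(OCc2ccccc2)cc(OCc2ccccc2)cc1OS(=O)(=O)C(F)(F)F | intermediate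
24 | methyl (2S,3R)-3-[4-(benzyloxy)phenyl]-2-{5-(benzyloxy)-2-[3,4-bis(benzyloxy)phenyl]-7-(methoxymethoxy)-4-oxo-4H-chromen-8-yl}-3-[(trimethylsilyl)oxy]propanoate | COC(=O)[C@@H](c1c(OCOC)cc(OCc2ccccc2)c2c(=O)cc(-c3ccc(OCc4ccccc4)c(OCc4ccccc4)c3)oc12)[C@@H](O[Si](C)(C)C)c1ccc(OCc2ccccc2)cc1 | intermediate
25 | 3,5-bis(benzyloxy)benzyne | C1#CC(OCc2ccccc2)=CC(OCc2ccccc2)=C1 | intermediate
26 | (2R,3S)-5,7-bis(benzyloxy)-2-[4-(benzyloxy)phenyl]-3-{5-(benzyloxy)-2-[3,4-bis(benzyloxy)phenyl]-7-(methoxymethoxy)-4-oxo-4H-chromen-8-yl}-2,3-dihydro-4H-chromen-4-one | O=C1c2c(OCc3ccccc3)cc(OCc3ccccc3)cc2O[C@@H](c2ccc(OCc3ccccc3)cc2)[C@@H]1c1c(OCOC)cc(OCc2ccccc2)c2c(=O)cc(-c3ccc(OCc4ccccc4)c(OCc4ccccc4)c3)oc12 | intermediate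
27 | (2R,3S)-5,7-bis(benzyloxy)-2-[4-(benzyloxy)phenyl]-3-{5-(benzyloxy)-2-[3,4-bis(benzyloxy)phenyl]-7-hydroxy-4-oxo-4H-chromen-8-yl}-2,3-dihydro-4H-chromen-4-one | O=C1c2c(OCc3ccccc3)cc(OCc3ccccc3)cc2O[C@@H](c2ccc(OCc3ccccc3)cc2)[C@@H]1c1c(O)cc(OCc2ccccc2)c2c(=O)cc(-c3ccc(OCc4ccccc4)c(OCc4ccccc4)c3)oc12 | intermediate
28 | 8-{(2R,3S)-5,7-bis(benzyloxy)-2-[4-(benzyloxy)phenyl]-4-oxo-3,4-dihydro-2H-chromen-3-yl}-5-(benzyloxy)-2-[3,4-bis(benzyloxy)phenyl]-4-oxo-4H-chromen-7-yl hydrogen sulfate | O=C1c2c(OCc3ccccc3)cc(OCc3ccccc3)cc2O[C@@H](c2ccc(OCc3ccccc3)cc2)[C@@H]1c1c(OS(=O)(=O)O)cc(OCc2ccccc2)c2c(=O)cc(-c3ccc(OCc4ccccc4)c(OCc4ccccc4)c3)oc12 | intermediate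
29 | 8-[(2R,3S)-5,7-dihydroxy-2-(4-hydroxyphenyl)-4-oxo-3,4-dihydro-2H-chromen-3-yl]-2-(3,4-dihydroxyphenyl)-5-hydroxy-4-oxo-4H-chromen-7-yl hydrogen sulfate | O=C1c2c(O)cc(O)cc2O[C@@H](c2ccc(O)cc2)[C@@H]1c1c(OS(=O)(=O)O)cc(O)c2c(=O)cc(-c3ccc(O)c(O)c3)oc12 | target

## Step count and least certain steps

Total: 14 steps. Longest linear sequence: 12 steps (steps 1 to 8, then 11 to 14); the branch to 23 (steps 9 and 10) joins at step 11.

**Step 11 (key step).** Three processes are most likely to go wrong:
- quenching of the aryl anion by a stray proton, which stops at the open aryl ether without acylation;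
- retro-aldol fragmentation of the transient alkoxide into 15 and an ester enolate;
- enolisation of C3 in the product by the methoxide set free, followed by expulsion of O1 from C2, which opens ring C and erodes the C2 configuration.

The fallback uses only known reaction types, sets out from 11 and 19 and returns at 26. Acid 11 would be coupled as in step 6 with (4S)-4-benzyl-1,3-oxazolidin-2-one to give the (4S)-configured imide F1. An Evans syn-aldol reaction with 15 (Bu2BOTf, i-Pr2NEt, CH2Cl2, −78 → 0 °C) should give the (2S,3S)-syn adduct F2. Mitsunobu etherification with 19 (PPh3, DIAD, toluene, 0 °C) should invert the carbinol and give the (2S,3R)-aryl ether imide F3. LiOH/H2O2 would remove the auxiliary to give the aryloxy acid F4. Intramolecular Friedel–Crafts acylation (trifluoroacetic anhydride, CH2Cl2, 0 °C) at either equivalent ortho position of the phloroglucinol-type ring then closes ring C to 26. If the acid also removes the methoxymethyl group, the product is 27, the next compound of the route.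

**Step 7.** The enolate carries an arene substituted at both ortho positions, so slow addition and reversal of the aldol before silylation could erode the anti selectivity. The sense of face selection also rests on the chelated-enolate model; the enantiomeric auxiliary would be used if the model fails. The fallback sets out from 14 and returns at 26. An Evans syn-aldol reaction of 14 with 15 (Bu2BOTf, i-Pr2NEt) should give the (2R,3R)-syn adduct F5, which already has the correct carbinol. MeOMgBr would give the syn methyl ester F6, silylation in the flask its silyl ether F7, and the conditions of step 11 the 2,3-cis flavanone F8. Brief treatment with catalytic DBU in CH2Cl2 at 0 °C should move C3 to the more stable trans arrangement and give 26. This accepts a thermodynamic correction at C3 in place of kinetic control in the aldol.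

**Step 3.** The allyl group may migrate in part to C6, and prolonged heating may cost the peri benzyl ether. The fallback sets out from 5 and returns at 9, replacing the sigmatropic route by halogenation and cross-coupling. MOMCl with i-Pr2NEt would give the 7-O-methoxymethyl flavone F9 and BnBr/K2CO3 its 5-O-benzyl ether F10. N-Iodosuccinimide in DMF should iodinate the fully O-alkylated ring at C8 to give the 8-iodoflavone F11. Stille coupling with allyltributylstannane (Pd(PPh3)4, DMF, 90 °C) would then give 9.

**Step 9.** Bromination para to the hydroxyl (between the two benzyloxy groups) or double bromination would lead, after step 10, to a silyl triflate that cannot give 25. The fallback sets out from 19 and returns at 23, replacing steps 9 and 10 by directed ortho-metalation. Isopropyl isocyanate with Et3N would give the carbamate F12. N-Silylation with TBSOTf/TMEDA, ortho-lithiation with n-BuLi at −78 °C between the carbamate and a benzyloxy group, and quenching with Me3SiCl would give the ortho-silyl carbamate F13. Et2NH and DBU in MeCN would release the ortho-silyl phenol F14, which PhNTf2 would convert in the same flask into 23.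

**Step 14.** Over-reduction (saturation of the flavone C2=C3 bond or hydrogenolytic opening of C2–O1) and hydrolysis of the sulfate, should the medium turn acidic, are the likely failures. The fallback sets out from 27, returns at 29 and replaces steps 13 and 14. 2,2,2-Trichloroethyl chlorosulfate with Et3N and DMAP would give the neutral, chromatographable sulfate diester F15. Transfer hydrogenolysis (Pd/C, HCO2NH4, MeOH/THF, rt) should remove the six benzyl groups and the trichloroethyl group together and give 29 as its ammonium salt.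

## Further compounds

F1 | step 11 | (4S)-4-benzyl-3-({5-(benzyloxy)-2-[3,4-bis(benzyloxy)phenyl]-7-(methoxymethoxy)-4-oxo-4H-chromen-8-yl}acetyl)-1,3-oxazolidin-2-one | O=C(Cc1c(OCOC)cc(OCc2ccccc2)c2c(=O)cc(-c3ccc(OCc4ccccc4)c(OCc4ccccc4)c3)oc12)N1[C@@H](Cc2ccccc2)COC1=O
F2 | step 11 | (4S)-4-benzyl-3-[(2S,3S)-3-[4-(benzyloxy)phenyl]-2-{5-(benzyloxy)-2-[3,4-bis(benzyloxy)phenyl]-7-(methoxymethoxy)-4-oxo-4H-chromen-8-yl}-3-hydroxypropanoyl]-1,3-oxazolidin-2-one | O=C([C@@H](c1c(OCOC)cc(OCc2ccccc2)c2c(=O)cc(-c3ccc(OCc4ccccc4)c(OCc4ccccc4)c3)oc12)[C@H](O)c1ccc(OCc2ccccc2)cc1)N1[C@@H](Cc2ccccc2)COC1=O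
F3 | step 11 | (4S)-4-benzyl-3-[(2S,3R)-3-[3,5-bis(benzyloxy)phenoxy]-3-[4-(benzyloxy)phenyl]-2-{5-(benzyloxy)-2-[3,4-bis(benzyloxy)phenyl]-7-(methoxymethoxy)-4-oxo-4H-chromen-8-yl}propanoyl]-1,3-oxazolidin-2-one | O=C([C@@H](c1c(OCOC)cc(OCc2ccccc2)c2c(=O)cc(-c3ccc(OCc4ccccc4)c(OCc4ccccc4)c3)oc12)[C@@H](Oc1cc(OCc2ccccc2)cc(OCc2ccccc2)c1)c1ccc(OCc2ccccc2)cc1)N1[C@@H](Cc2ccccc2)COC1=O
F4 | step 11 | (2S,3R)-3-[3,5-bis(benzyloxy)phenoxy]-3-[4-(benzyloxy)phenyl]-2-{5-(benzyloxy)-2-[3,4-bis(benzyloxy)phenyl]-7-(methoxymethoxy)-4-oxo-4H-chromen-8-yl}propanoic acid | O=C(O)[C@@H](c1c(OCOC)cc(OCc2ccccc2)c2c(=O)cc(-c3ccc(OCc4ccccc4)c(OCc4ccccc4)c3)oc12)[C@@H](Oc1cc(OCc2ccccc2)cc(OCc2ccccc2)c1)c1ccc(OCc2ccccc2)cc1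
F5 | step 7 | (4R)-4-benzyl-3-[(2R,3R)-3-[4-(benzyloxy)phenyl]-2-{5-(benzyloxy)-2-[3,4-bis(benzyloxy)phenyl]-7-(methoxymethoxy)-4-oxo-4H-chromen-8-yl}-3-hydroxypropanoyl]-1,3-oxazolidin-2-one | O=C([C@H](c1c(OCOC)cc(OCc2ccccc2)c2c(=O)cc(-c3ccc(OCc4ccccc4)c(OCc4ccccc4)c3)oc12)[C@@H](O)c1ccc(OCc2ccccc2)cc1)N1[C@H](Cc2ccccc2)COC1=O
F6 | step 7 | methyl (2R,3R)-3-[4-(benzyloxy)phenyl]-2-{5-(benzyloxy)-2-[3,4-bis(benzyloxy)phenyl]-7-(methoxymethoxy)-4-oxo-4H-chromen-8-yl}-3-hydroxypropanoate | COC(=O)[C@H](c1c(OCOC)cc(OCc2ccccc2)c2c(=O)cc(-c3ccc(OCc4ccccc4)c(OCc4ccccc4)c3)oc12)[C@@H](O)c1ccc(OCc2ccccc2)cc1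
F7 | step 7 | trimethylsilyl ether of F6 | COC(=O)[C@H](c1c(OCOC)cc(OCc2ccccc2)c2c(=O)cc(-c3ccc(OCc4ccccc4)c(OCc4ccccc4)c3)oc12)[C@@H](O[Si](C)(C)C)c1ccc(OCc2ccccc2)cc1
F8 | step 7 | (2R,3R)-5,7-bis(benzyloxy)-2-[4-(benzyloxy)phenyl]-3-{5-(benzyloxy)-2-[3,4-bis(benzyloxy)phenyl]-7-(methoxymethoxy)-4-oxo-4H-chromen-8-yl}-2,3-dihydro-4H-chromen-4-one (2,3-cis) | O=C1c2c(OCc3ccccc3)cc(OCc3ccccc3)cc2O[C@@H](c2ccc(OCc3ccccc3)cc2)[C@H]1c1c(OCOC)cc(OCc2ccccc2)c2c(=O)cc(-c3ccc(OCc4ccccc4)c(OCc4ccccc4)c3)oc12
F9 | step 3 | 2-[3,4-bis(benzyloxy)phenyl]-5-hydroxy-7-(methoxymethoxy)-4H-chromen-4-one | COCOc1cc(O)c2c(=O)cc(-c3ccc(OCc4ccccc4)c(OCc4ccccc4)c3)oc2c1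
F10 | step 3 | 5-(benzyloxy)-2-[3,4-bis(benzyloxy)phenyl]-7-(methoxymethoxy)-4H-chromen-4-one | COCOc1cc(OCc2ccccc2)c2c(=O)cc(-c3ccc(OCc4ccccc4)c(OCc4ccccc4)c3)oc2c1
F11 | step 3 | 5-(benzyloxy)-2-[3,4-bis(benzyloxy)phenyl]-8-iodo-7-(methoxymethoxy)-4H-chromen-4-one | COCOc1cc(OCc2ccccc2)c2c(=O)cc(-c3ccc(OCc4ccccc4)c(OCc4ccccc4)c3)oc2c1I
F12 | step 9 | 3,5-bis(benzyloxy)phenyl N-isopropylcarbamate | CC(C)NC(=O)Oc1cc(OCc2ccccc2)cc(OCc2ccccc2)c1
F13 | step 9 | 3,5-bis(benzyloxy)-2-(trimethylsilyl)phenyl N-isopropylcarbamate | CC(C)NC(=O)Oc1cc(OCc2ccccc2)cc(OCc2ccccc2)c1[Si](C)(C)C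
F14 | step 9 | 3,5-bis(benzyloxy)-2-(trimethylsilyl)phenol | Oc1cc(OCc2ccccc2)cc(OCc2ccccc2)c1[Si](C)(C)C
F15 | step 14 | 8-{(2R,3S)-5,7-bis(benzyloxy)-2-[4-(benzyloxy)phenyl]-4-oxo-3,4-dihydro-2H-chromen-3-yl}-5-(benzyloxy)-2-[3,4-bis(benzyloxy)phenyl]-4-oxo-4H-chromen-7-yl 2,2,2-trichloroethyl sulfate | O=C1c2c(OCc3ccccc3)cc(OCc3ccccc3)cc2O[C@@H](c2ccc(OCc3ccccc3)cc2)[C@@H]1c1c(OS(=O)(=O)OCC(Cl)(Cl)Cl)cc(OCc2ccccc2)c2c(=O)cc(-c3ccc(OCc4ccccc4)c(OCc4ccccc4)c3)oc12
A1 | alternative 1 | 1-[2,4-bis(benzyloxy)-6-fluorophenyl]-3-[4-(benzyloxy)phenyl]-2-{5-(benzyloxy)-2-[3,4-bis(benzyloxy)phenyl]-4-oxo-7-[(triisopropylsilyl)oxy]-4H-chromen-8-yl}-3-(4,4,5,5-tetramethyl-1,3,2-dioxaborolan-2-yl)propan-1-one (anti, configured as in the target) | O=C(c1c(F)cc(OCc2ccccc2)cc1OCc1ccccc1)[C@@H](c1c(O[Si](C(C)C)(C(C)C)C(C)C)cc(OCc2ccccc2)c2c(=O)cc(-c3ccc(OCc4ccccc4)c(OCc4ccccc4)c3)oc12)[C@@H](B1OC(C)(C)C(C)(C)O1)c1ccc(OCc2ccccc2)cc1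
A2 | alternative 1 | 5-(benzyloxy)-2-[3,4-bis(benzyloxy)phenyl]-8-[(E)-2-(4,4,5,5-tetramethyl-1,3,2-dioxaborolan-2-yl)ethenyl]-7-[(triisopropylsilyl)oxy]-4H-chromen-4-one | CC1(C)OB(/C=C/c2c(O[Si](C(C)C)(C(C)C)C(C)C)cc(OCc3ccccc3)c3c(=O)cc(-c4ccc(OCc5ccccc5)c(OCc5ccccc5)c4)oc23)OC1(C)C
A3 | alternative 1 | 4-(benzyloxy)phenyllithium | [Li]c1ccc(OCc2ccccc2)cc1
A4 | alternative 1 | 2,4-bis(benzyloxy)-6-fluorobenzoyl chloride | O=C(Cl)c1c(F)cc(OCc2ccccc2)cc1OCc1ccccc1
A5 | alternative 2 | (2R,3S)-5,7-bis(benzyloxy)-2-[4-(benzyloxy)phenyl]-3-{5-(benzyloxy)-2-[3,4-bis(benzyloxy)phenyl]-7-hydroxy-4-oxo-4H-chromen-8-yl}-2,3-dihydro-4H-chromen-4-one (identical with 27) | O=C1c2c(OCc3ccccc3)cc(OCc3ccccc3)cc2O[C@@H](c2ccc(OCc3ccccc3)cc2)[C@@H]1c1c(O)cc(OCc2ccccc2)c2c(=O)cc(-c3ccc(OCc4ccccc4)c(OCc4ccccc4)c3)oc12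
A6 | alternative 2 | 2,4-bis(benzyloxy)-6-{(1S)-1-[4-(benzyloxy)phenyl]-2-{5-(benzyloxy)-2-[3,4-bis(benzyloxy)phenyl]-7-hydroxy-4-oxo-4H-chromen-8-yl}-2-(4-methylbenzenesulfonyl)ethoxy}benzaldehyde (sulfonyl-bearing carbon as either epimer) | O=Cc1c(OCc2ccccc2)cc(OCc2ccccc2)cc1O[C@@H](c1ccc(OCc2ccccc2)cc1)C(c1c(O)cc(OCc2ccccc2)c2c(=O)cc(-c3ccc(OCc4ccccc4)c(OCc4ccccc4)c3)oc12)S(=O)(=O)c1ccc(C)cc1
A7 | alternative 3 | 4-[(2R,3S)-5,7-bis(benzyloxy)-3-{5-(benzyloxy)-2-[3,4-bis(benzyloxy)phenyl]-4-oxo-7-[(triisopropylsilyl)oxy]-4H-chromen-8-yl}-4-oxo-3,4-dihydro-2H-chromen-2-yl]phenyl acetate | O=C1c2c(OCc3ccccc3)cc(OCc3ccccc3)cc2O[C@@H](c2ccc(OC(C)=O)cc2)[C@@H]1c1c(O[Si](C(C)C)(C(C)C)C(C)C)cc(OCc2ccccc2)c2c(=O)cc(-c3ccc(OCc4ccccc4)c(OCc4ccccc4)c3)oc12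
A8 | alternative 3 | 4-[(1S)-3-[2,4-bis(benzyloxy)-6-hydroxyphenyl]-1-{5-(benzyloxy)-2-[3,4-bis(benzyloxy)phenyl]-4-oxo-7-[(triisopropylsilyl)oxy]-4H-chromen-8-yl}-3-oxopropyl]phenyl acetate | CC(=O)Oc1ccc(cc1)[C@H](CC(=O)c1c(O)cc(OCc2ccccc2)cc1OCc1ccccc1)c1c(O[Si](C(C)C)(C(C)C)C(C)C)cc(OCc2ccccc2)c2c(=O)cc(-c3ccc(OCc4ccccc4)c(OCc4ccccc4)c3)oc12
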